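(The earlier runs and the new flask were generated by integration for substances that don't exist; the scatter is artificial.)

3 questions, 2 earlier runs, and I reckon by hand before any integrator gets a say.

| setting | dawn | midnight | east | west |
|---|---|---|---|---|
| electrophile | 0.69 M | 0.69 M | 0.69 M | 0.69 M |
| nucleophile | 0.52 M | 1.1 M | 0.690 M | 1.40 M |
| solid base | 0.69 M | 0.69 M | 0.690 M | 0.690 M |
| remark | run made earlier | run made earlier |  |  |
| time |  |  | 5.0 h | 5.0 h |

| run | time / h | electrophile / % | target / % |
|---|---|---|---|
| dawn | 0.250 | 90 | 10 |
| dawn | 0.667 | 82 | 18 |
| dawn | 1.33 | 76 | 23 |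
| dawn | 2.00 | 75 | 23 |
| dawn | 2.50 | 74 | 28 |
| dawn | 4.00 | 72 | 28 |
| midnight | 0.250 | 80 | 17 |
| midnight | 0.667 | 68 | 31 |
| midnight | 1.33 | 62 | 41 |
| midnight | 2.00 | 59 | 42 |
| midnight | 2.50 | 57 | 43 |
| midnight | 4.00 | 54 | 44 |

(standard deviation of a reading: 1.5 percentage points)

- solid base is a solid; its amount is given per volume of the solution
- at the start none of the solid base is in solution

* part of the electrophile that has reacted at the end, east
* part of the electrophile that has reacted at the end, west
* what raising the concentration of nucleophile from its lowest to its highest value here does to the part of the electrophile that has reacted (changes below 5 percentage points count as none) (it rises / it falls / no change)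

1. First rung, the burst. By 0.250 h dawn has lost 10.0 % of its electrophile and midnight 20.0 %, twice as much, on about twice the nucleophile.
2. Next rung, the stall. By 1.33 h dawn has lost 24.0 % of the 28.0 % it loses by 4.00 h, yet 72 % of the electrophile is still there.
3. Last rung, the creep. From 2.00 h to 4.00 h dawn loses 3 percentage points and midnight 5 points. I leave this out, so my numbers may read a little low.
4. I call ln(charged electrophile / electrophile left) the dose, and divide it by c(nucleophile) charged. From the last readings, at 4.00 h, that gives the dose per molar: 0.632 L mol⁻¹ in dawn and 0.560 L mol⁻¹ in midnight, smaller.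
5. The large part is a constant dose per molar, and I compute only the correction: the fall in dose per molar for each molar of added nucleophile, 0.123 L² mol⁻². It is read off the readings and carries their scatter.
6. For east I reckon a dose per molar of 0.611 L mol⁻¹, so I expect 34.4 % reacted. For west I reckon 0.523 L mol⁻¹, so I expect 51.9 % reacted. On this reckoning conversion rises by 18 points.

The forecast gives 36 % for east and 56 % for west, and says it rises, adding “I allow slight creep by 5 h”; both its numbers stand above mine.

The flask gives 33.9 % for east and 50.5 % for west; it rises, by 17 points.

    electrophile + nucleophile → acid set free + target (k = 1.10 L mol⁻¹ h⁻¹)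
    nucleophile + acid set free ⇌ protonated nucleophile, settled at all times (K = 7500 L mol⁻¹)
    acid set free + free base ⇌ salt of the base, settled at all times (K = 22.0 L mol⁻¹)
    solid base ⇌ free base, rate k4*(cs4 - [free base]) while solid is left; crystals form when [free base] > cs4 (solubility = 0.140 M, k = 0.140 h⁻¹)
    2 nucleophile → homo dimer (k = 1.10 L mol⁻¹ h⁻¹)
    free base → decomposition product (k = 3.90 × 10⁻⁴ h⁻¹)

West's dose per molar comes out at 0.502 L mol⁻¹ against my 0.523 L mol⁻¹. At 0.135 h in west, nucleophile goes to homo dimer 2.9 times as fast as to target, and by 1.00 h that loss has behind it 96 % of its turnover up to 5.0 h. At 5.00 h in west the ratio is 0.055, and unbound nucleophile, the limiting reagent, stands at 0.68 % of its charge against 50 % for electrophile. For a flask like west with 2.4 M of nucleophile, the same fall gives 61.7 %, and that flask gives 63.0 %.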